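**Plan**

Numbering follows chromane: O1, C2, C3, C4, C4a, C5–C8, C8a. Ring A is the carbocycle C4a–C5–C6–C7–C8–C8a, ring B the dihydropyranone O1–C2–C3–C4–C4a–C8a. Geranyl = (2E)-3,7-dimethylocta-2,6-dien-1-yl.
Retrosynthesis: cut C4–C4a (ring B, intramolecular C-acylation), then C5–C6 and C4a=C8a together (ring A), then C6–C7 (ketone from an acid chloride), O1–C8a (ester) and C8–geranyl (malonate alkylation).
Enabling feature: ring A is an enolised cyclic β-triketone in which C4a=C8a is an enol-ether bond whose oxygen is O1, and C5 is a carbonyl carbon between C4a and the enolisable C6. C4a–C5 is therefore a ketene-level two-carbon unit that Ph3P=C=C=O can insert between the C6 enolate and the ester carbonyl C8a of an acyclic β-keto ester (C-acylation, then Wittig olefination of the ester), with O1 already fixed on C8a.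
Forward: the chain C6–C7–C8–C8a–O1–C2–C3–C4 is joined first, ring A arises in the key step, ring B last.
Stereochemistry: C8 (R) from enzymatic desymmetrisation of prochiral dimethyl geranyl(methyl)malonate, a quaternary centre that cannot epimerise. C2 (S) from commercial tert-butyl (S)-3-hydroxybutanoate, whose C–O bond is never broken and which meets no base once the C4 ketone exists.

Key step: step 6

Assumption: the esterase is taken to deliver the (R)-half-ester, by analogy with other dimethyl 2-alkyl-2-methylmalonates bearing a long chain; a minor enantiomer becomes a separable diastereomer at the next stage.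
Remark: the CIP descriptor of the quaternary carbon alternates between R and S along the route only because substituent priorities change; its spatial arrangement is never altered.

**Route**

Step 1
Reactants: 1 dimethyl 2-methylpropanedioate; 2 geranyl bromide, (2E)-1-bromo-3,7-dimethylocta-2,6-diene
Product: 3 dimethyl 2-geranyl-2-methylpropanedioate
Conditions: NaH, THF, 0 °C → rt
Reagents that add atoms: none
Why: Malonate alkylation (SN2): the sodium enolate of 1 displaces bromide at the primary allylic carbon of 2 with the E double bond kept, and the product is prochiral, so no stereocentre is set yet.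

Step 2
Reactants: 3 dimethyl 2-geranyl-2-methylpropanedioate
Product: 4 (2R)-2-geranyl-3-methoxy-2-methyl-3-oxopropanoic acid
Conditions: pig liver esterase, 0.1 M NaH2PO4/Na2HPO4 buffer pH 7.5, 10 vol % DMSO, 25 °C; acidify to pH 2, extract
Reagents that add atoms: water (O)
Why: Enzymatic desymmetrisation by a carboxylesterase (serine hydrolase): the enzyme hydrolyses one of the two enantiotopic methyl esters of 3, which should set the quaternary centre as R, and a centre without hydrogen cannot epimerise later.

Step 3
Reactants: 4 (2R)-2-geranyl-3-methoxy-2-methyl-3-oxopropanoic acid; 5 tert-butyl (3S)-3-hydroxybutanoate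
Product: 6 1-[(2S)-4-tert-butoxy-4-oxobutan-2-yl] 3-methyl (2S)-2-geranyl-2-methylpropanedioate
Conditions: DCC, DMAP (cat.), CH2Cl2, 0 °C → rt
Reagents that add atoms: none
Why: Steglich esterification: the carbodiimide-activated acid is passed by DMAP to the secondary alcohol, whose C–O bond is not broken, so C2 stays S, and the epimer arising from any minor enantiomer of 4 is a diastereomer that should be removable by chromatography here.

Step 4
Reactants: 6 1-[(2S)-4-tert-butoxy-4-oxobutan-2-yl] 3-methyl (2S)-2-geranyl-2-methylpropanedioate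
Product: 7 (2S)-3-{[(2S)-4-tert-butoxy-4-oxobutan-2-yl]oxy}-2-geranyl-2-methyl-3-oxopropanoic acid
Conditions: LiI, EtOAc, reflux, dark; cold 1 M HCl work-up
Reagents that add atoms: none
Why: Nucleophilic ester dealkylation (SN2 by iodide at the O–CH3 carbon): only the methyl ester offers an unhindered alkyl carbon, so the secondary-alkyl and tert-butyl esters and both stereocentres should stay untouched.

Step 5
Reactants: 7 (2S)-3-{[(2S)-4-tert-butoxy-4-oxobutan-2-yl]oxy}-2-geranyl-2-methyl-3-oxopropanoic acid; 8 5-bromo-2-methylpent-2-ene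
Product: 11 (2S)-4-tert-butoxy-4-oxobutan-2-yl (2S)-2-geranyl-2,7-dimethyl-3-oxooct-6-enoate, via acid chloride 9 (not isolated), via Grignard reagent 10 (not isolated)
Conditions: 7, 1-chloro-N,N,2-trimethylprop-1-en-1-amine, CH2Cl2, 0 °C → rt; separately 8, Mg, THF; then combine with Fe(acac)3 (3 mol %), THF, −78 °C
Reagents that add atoms: none
Why: Acid chloride formation under neutral conditions followed by iron-catalysed acylation of a Grignard reagent: the cross-coupling should be faster at −78 °C than addition of the Grignard reagent to the esters or to the ketone formed, and the quaternary centre has no α-hydrogen to lose.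

Step 6
Reactants: 11 (2S)-4-tert-butoxy-4-oxobutan-2-yl (2S)-2-geranyl-2,7-dimethyl-3-oxooct-6-enoate; 12 (triphenylphosphoranylidene)ketene, Ph3P=C=C=O
Product: 15 tert-butyl (3S)-3-{[(6R)-6-geranyl-3-hydroxy-6-methyl-4-(3-methylbut-2-en-1-yl)-5-oxocyclohexa-1,3-dien-1-yl]oxy}butanoate, via lithium enolate 13 (not isolated), via acyl ylide 14 (not isolated)
Conditions: LiN(SiMe3)2 (1.05 equiv), THF, −78 °C; 12 (1.2 equiv), −78 °C → rt; then toluene, 90 °C; cold 0.5 M HCl work-up
Reagents that add atoms: none
Why: Proposed new method: LiN(SiMe3)2 removes a C6–H of 11 (the only ketone α-CH2, since C8 is quaternary and the ester α-CH2 at C3 is several pKa units less acidic), and the enolate carbon adds to the central sp carbon of Ph3P=C=C=O to form C5–C6; proton transfer from the now doubly activated C6–H gives acyl ylide 14, whose ylide carbon C4a is only weakly stabilised because its carbonyl C5 is part of a β-diketonate. On heating, C4a attacks the ester carbonyl C8a (6-exo-trig, oxaphosphetane, loss of Ph3PO), which closes ring A as the C4a=C8a enol ether and leaves O1 on C8a, i.e. a Wittig olefination of an ester carbonyl. The closest known reaction types are the domino addition–intramolecular Wittig ester olefination of Ph3P=C=C=O with α-hydroxy esters (tetronates), its C-acylation of cyclic 1,3-dicarbonyl C–H acids and of Grignard reagents, and chromone formation by intramolecular Wittig reaction of acyl ylides with ester carbonyls; a ketone enolate as the carbon nucleophile and closure of a carbocycle are the new elements. No stereocentre is formed: C8 is quaternary and C2 is not deprotonated, so both are carried through unchanged. The step needs C- over O-acylation of the enolate (lithium counter-ion in THF at low temperature; an O-adduct would go on to a 2-pyranone) and olefination of C8a and not of the tert-butyl ester, which ring size (six- against ten-membered) and the bulk of the tert-butyl group should secure.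

Step 7
Reactants: 15 tert-butyl (3S)-3-{[(6R)-6-geranyl-3-hydroxy-6-methyl-4-(3-methylbut-2-en-1-yl)-5-oxocyclohexa-1,3-dien-1-yl]oxy}butanoate
Product: 17 (3S)-3-{[(6R)-6-geranyl-3-hydroxy-6-methyl-4-(3-methylbut-2-en-1-yl)-5-oxocyclohexa-1,3-dien-1-yl]oxy}butanoic acid, via bis-silyl derivative 16 (not isolated)
Conditions: Me3SiOTf (3 equiv), 2,6-lutidine (4 equiv), CH2Cl2, 0 °C; aqueous pH 4 work-up
Reagents that add atoms: none
Why: Silyl triflate-mediated cleavage of a tert-butyl ester (loss of isobutene from the O-silylated ester, buffered by 2,6-lutidine): no Brønsted acid able to protonate the prenyl and geranyl double bonds is present, the silyl ester and silyl enol ether are hydrolysed on work-up, and neither stereocentre is involved.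

Step 8
Reactants: 17 (3S)-3-{[(6R)-6-geranyl-3-hydroxy-6-methyl-4-(3-methylbut-2-en-1-yl)-5-oxocyclohexa-1,3-dien-1-yl]oxy}butanoic acid
Product: 19 (2S,8R)-8-geranyl-5-hydroxy-2,8-dimethyl-6-(3-methylbut-2-en-1-yl)-2,3-dihydro-4H-chromene-4,7(8H)-dione, via mixed anhydride 18 (not isolated)
Conditions: (CF3CO)2O (1.5 equiv), CH2Cl2, 0 °C → rt; pH 7 aqueous work-up
Reagents that add atoms: none
Why: Intramolecular Friedel–Crafts-type C-acylation through the mixed trifluoroacetic anhydride, the way 3-aryloxypropanoic acids close to chroman-4-ones: the enol-ether carbon C4a, flanked by the O1-bearing C8a and the enolic C5, attacks the activated acyl carbon C4 in a 6-exo-trig closure of ring B (C6 would need an eight-membered ring), and since no base is present the β-alkoxy ketone cannot eliminate, so C2 stays S and C8 stays R.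

**Compound list**

1 | dimethyl 2-methylpropanedioate | COC(=O)C(C)C(=O)OC | starting material
2 | geranyl bromide, (2E)-1-bromo-3,7-dimethylocta-2,6-diene | CC(C)=CCC/C(C)=C/CBr | starting material
3 | dimethyl 2-geranyl-2-methylpropanedioate | CC(C)=CCC/C(C)=C/CC(C)(C(=O)OC)C(=O)OC | intermediate
4 | (2R)-2-geranyl-3-methoxy-2-methyl-3-oxopropanoic acid | CC(C)=CCC/C(C)=C/C[C@@](C)(C(=O)OC)C(=O)O | intermediate
5 | tert-butyl (3S)-3-hydroxybutanoate | C[C@H](O)CC(=O)OC(C)(C)C | starting material
6 | 1-[(2S)-4-tert-butoxy-4-oxobutan-2-yl] 3-methyl (2S)-2-geranyl-2-methylpropanedioate | CC(C)=CCC/C(C)=C/C[C@@](C)(C(=O)OC)C(=O)O[C@@H](C)CC(=O)OC(C)(C)C | intermediate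
7 | (2S)-3-{[(2S)-4-tert-butoxy-4-oxobutan-2-yl]oxy}-2-geranyl-2-methyl-3-oxopropanoic acid | CC(C)=CCC/C(C)=C/C[C@@](C)(C(=O)O)C(=O)O[C@@H](C)CC(=O)OC(C)(C)C | intermediate
8 | 5-bromo-2-methylpent-2-ene | CC(C)=CCCBr | starting material
9 | (2S)-4-tert-butoxy-4-oxobutan-2-yl (2R)-3-chloro-2-geranyl-2-methyl-3-oxopropanoate (acid chloride of 7) | CC(C)=CCC/C(C)=C/C[C@@](C)(C(Cl)=O)C(=O)O[C@@H](C)CC(=O)OC(C)(C)C | intermediate
10 | (4-methylpent-3-en-1-yl)magnesium bromide | CC(C)=CCC[Mg]Br | intermediate
11 | (2S)-4-tert-butoxy-4-oxobutan-2-yl (2S)-2-geranyl-2,7-dimethyl-3-oxooct-6-enoate | CC(C)=CCC/C(C)=C/C[C@@](C)(C(=O)CCC=C(C)C)C(=O)O[C@@H](C)CC(=O)OC(C)(C)C | intermediate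
12 | (triphenylphosphoranylidene)ketene | O=C=C=P(c1ccccc1)(c1ccccc1)c1ccccc1 | starting material
13 | lithium (Z)-enolate of 11 at the ketone (C7–O, C6=C7), both stereocentres as in 11 | CC(C)=CCC/C(C)=C/C[C@@](C)(/C(O[Li])=C/CC=C(C)C)C(=O)O[C@@H](C)CC(=O)OC(C)(C)C | intermediate
14 | lithium enolate of the C6-[(triphenylphosphoranylidene)acetyl] derivative of 11 (acyl ylide), both stereocentres as in 11 | CC(C)=CCC/C(C)=C/C[C@@](C)(C(=O)C(CC=C(C)C)=C(O[Li])C=P(c1ccccc1)(c1ccccc1)c1ccccc1)C(=O)O[C@@H](C)CC(=O)OC(C)(C)C | intermediate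
15 | tert-butyl (3S)-3-{[(6R)-6-geranyl-3-hydroxy-6-methyl-4-(3-methylbut-2-en-1-yl)-5-oxocyclohexa-1,3-dien-1-yl]oxy}butanoate | CC(C)=CCC/C(C)=C/C[C@@]1(C)C(=O)C(CC=C(C)C)=C(O)C=C1O[C@@H](C)CC(=O)OC(C)(C)C | intermediate
16 | trimethylsilyl ester and C5 trimethylsilyl enol ether of 17 (3S, 6R) | CC(C)=CCC/C(C)=C/C[C@@]1(C)C(=O)C(CC=C(C)C)=C(O[Si](C)(C)C)C=C1O[C@@H](C)CC(=O)O[Si](C)(C)C | intermediate
17 | (3S)-3-{[(6R)-6-geranyl-3-hydroxy-6-methyl-4-(3-methylbut-2-en-1-yl)-5-oxocyclohexa-1,3-dien-1-yl]oxy}butanoic acid | CC(C)=CCC/C(C)=C/C[C@@]1(C)C(=O)C(CC=C(C)C)=C(O)C=C1O[C@@H](C)CC(=O)O | intermediate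
18 | mixed anhydride of 17 with trifluoroacetic acid (3S, 6R) | CC(C)=CCC/C(C)=C/C[C@@]1(C)C(=O)C(CC=C(C)C)=C(O)C=C1O[C@@H](C)CC(=O)OC(=O)C(F)(F)F | intermediate
19 | (2S,8R)-8-[(2E)-3,7-dimethylocta-2,6-dien-1-yl]-5-hydroxy-2,8-dimethyl-6-(3-methylbut-2-en-1-yl)-2,3-dihydro-4H-chromene-4,7(8H)-dione | CC(C)=CCC/C(C)=C/C[C@@]1(C)C(=O)C(CC=C(C)C)=C(O)C2=C1O[C@@H](C)CC2=O | target

**Step count and risks**

Total steps: 8. Longest linear sequence: 8 steps (1 → 19).

Steps most likely to fail:

1. Step 6 (Proposed new method). The enolate may be acylated at oxygen instead of carbon by the cumulated ylide, or the olefination of the hindered ester carbonyl C8a may be too slow, so that the acyl ylide decomposes on heating. The fallback closes ring B before ring A with known anionic chemistry and sets out from 11.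
   - The tert-butyl ester is cleaved (Me3SiOTf, 2,6-lutidine) to the acid F1.
   - F1 is condensed with 2,2-dimethyl-1,3-dioxane-4,6-dione (DCC, DMAP) to the acyl dioxanedione F2, which is heated in ethanol to the β-keto ester F3.
   - LiN(SiMe3)2 then moves the acyl group from O1 to the C4a enolate (Baker–Venkataraman-type O→C acyl shift) to give the hydroxy tricarbonyl compound F4.
   - Camphorsulfonic acid in benzene over molecular sieves cyclises and dehydrates F4 to the dihydropyranone ester F5. At this stage C8a is the only ketone within reach of the hydroxyl, so O1 ends on C8a.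
   - A Dieckmann condensation of the C6 enolate onto the C5 ester (LiN(SiMe3)2, THF, −78 °C, kept short and cold because the ring B ketone can lose O1 by β-elimination) closes ring A, and the sequence comes back to the route at 19.

2. Step 8. The ring may be too poor a nucleophile once its enol is O-trifluoroacetylated, or the liberated CF3CO2H may trigger attack of the enol oxygen on the prenyl double bond (chroman formation) and cyclisation of the geranyl chain. The fallback replaces acid-mediated closure by neutral acyl transfer and sets out from 17. 2,2'-Dipyridyl disulfide and PPh3 convert the acid into the S-(2-pyridyl) thioester F6. On warming in toluene the acidic ring enol protonates the pyridine nitrogen, and C4a is acylated by the doubly activated thioester with loss of pyridine-2-thione, without any strong acid. The product is 19.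

3. Step 2. The esterase may discriminate the enantiotopic esters poorly or in the opposite sense with the long lipophilic geranyl chain, or turn over slowly because of low solubility. The fallback is a resolution through diastereomers and sets out from 3. One equivalent of KOH in methanol gives the racemic half-ester F7. Esterification with 5 as in step 3 gives 6 together with its epimer at the quaternary carbon F8. The two diastereomers are separated by preparative chromatography, and the sequence rejoins the route at 6.

**Further compounds**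

F1 | step 6 | (3S)-3-{[(2S)-2-geranyl-2,7-dimethyl-3-oxooct-6-enoyl]oxy}butanoic acid | CC(C)=CCC/C(C)=C/C[C@@](C)(C(=O)CCC=C(C)C)C(=O)O[C@@H](C)CC(=O)O
F2 | step 6 | 5-acyl-2,2-dimethyl-1,3-dioxane-4,6-dione (enol form) derived from F1, stereocentres as in 11 | CC(C)=CCC/C(C)=C/C[C@@](C)(C(=O)CCC=C(C)C)C(=O)O[C@@H](C)CC(O)=C1C(=O)OC(C)(C)OC1=O
F3 | step 6 | ethyl (5S)-5-{[(2S)-2-geranyl-2,7-dimethyl-3-oxooct-6-enoyl]oxy}-3-oxohexanoate | CC(C)=CCC/C(C)=C/C[C@@](C)(C(=O)CCC=C(C)C)C(=O)O[C@@H](C)CC(=O)CC(=O)OCC
F4 | step 6 | ethyl 2-[(3S)-3-hydroxybutanoyl]-4-geranyl-4,9-dimethyl-3,5-dioxodec-8-enoate, quaternary centre as in 11 | CC(C)=CCC/C(C)=C/C[C@@](C)(C(=O)CCC=C(C)C)C(=O)C(C(=O)OCC)C(=O)C[C@H](C)O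
F5 | step 6 | ethyl (6S)-6-methyl-4-oxo-5,6-dihydro-4H-pyran-3-carboxylate carrying at C2 the group C(CH3)(geranyl)C(=O)CH2CH2CH=C(CH3)2, quaternary centre as in 11 | CC(C)=CCC/C(C)=C/C[C@@](C)(C(=O)CCC=C(C)C)C1=C(C(=O)OCC)C(=O)C[C@H](C)O1
F6 | step 8 | S-(pyridin-2-yl) thioester of 17 (3S, 6R) | CC(C)=CCC/C(C)=C/C[C@@]1(C)C(=O)C(CC=C(C)C)=C(O)C=C1O[C@@H](C)CC(=O)Sc1ccccn1
F7 | step 2 | racemic 2-geranyl-3-methoxy-2-methyl-3-oxopropanoic acid | CC(C)=CCC/C(C)=C/CC(C)(C(=O)OC)C(=O)O
F8 | step 2 | 1-[(2S)-4-tert-butoxy-4-oxobutan-2-yl] 3-methyl (2R)-2-geranyl-2-methylpropanedioate (epimer of 6 at the quaternary carbon) | CC(C)=CCC/C(C)=C/C[C@](C)(C(=O)OC)C(=O)O[C@@H](C)CC(=O)OC(C)(C)C
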